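The target in the eta run read 55.6% at 50.0 h, with the solid electrophile at 0%, so I had to reckon how much of what leaves the solid has reacted.

| setting | zeta | eta | autumn | noon |
|---|---|---|---|---|
| solid electrophile | 20 mM | 20 mM | 20 mM | 20 mM |
| nucleophile | 60 mM | 60 mM | 60.0 mM | 60.0 mM |
| free base | 3.3 mM (fed, over 25 h) | 9.1 mM (fed, over 25 h) | 6.00 mM (fed, over 25 h) | 12.0 mM (fed, over 25 h) |
| remark | run made earlier | run made earlier |  |  |
| time |  |  | 2.0 d | 2.0 d |

| run | time / h | solid electrophile / % | target / % |
|---|---|---|---|
| zeta | 4.00 | 88.3 | 2.4 |
| zeta | 6.00 | 84.3 | 4.6 |
| zeta | 8.00 | 79.6 | 7.7 |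
| zeta | 15.0 | 64.8 | 17.0 |
| zeta | 20.0 | 54.3 | 24.6 |
| zeta | 30.0 | 35.5 | 38.0 |
| zeta | 50.0 | 0.2 | 54.7 |
| eta | 2.50 | 92.7 | 1.2 |
| eta | 8.00 | 79.0 | 6.9 |
| eta | 15.0 | 65.0 | 17.1 |
| eta | 20.0 | 55.5 | 25.0 |
| eta | 30.0 | 35.8 | 37.6 |
| eta | 40.0 | 16.9 | 47.5 |
| eta | 50.0 | 0 | 55.6 |

(each reading ± 0.3 percentage points)

* part of the solid electrophile that has reacted (what has only dissolved counts as not reacted) at the end, autumn
* part of the solid electrophile that has reacted (what has only dissolved counts as not reacted) at the end, noon
* what raising the concentration of free base from its lowest to its highest value here does to the part of the solid electrophile that has reacted (what has only dissolved counts as not reacted) (changes below 5 percentage points count as none) (no change / it rises / it falls)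

- the numbers in the tables scatter by 0.3 percentage points (one standard deviation)
- at the start none of the solid electrophile is in solution
- what has only dissolved of solid electrophile counts as not reacted

I began with two extreme flasks. If a dissolved molecule reacted at once, the part reacted would equal the solid lost. In the eta run the solid fell 19 percentage points in 10.0 h, and continuing that line from 40.0 h left 1.78% at 2.0 d, so this extreme gave 98.2%. If a dissolved molecule never reacted, the part reacted would be nothing.

So I followed one molecule between dissolving and reacting. At 15.0 h in the eta run, the charge minus solid and target was 17.9%, which I took as dissolved stock, while the target gained 18 points in 12.0 h. Stock divided by that rate gave the waiting time (residence time), 11.9 h. That is about a quarter of 2.0 d, so I placed the flask nearer the first extreme, but clearly under it.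

I assumed the waiting time held. Stock is inflow times waiting time, 22.4%, so I reckoned 75.8% reacted in autumn and noon. The eta gap at 50.0 h, 44.4%, is larger than that stock, so I counted the rest as a second reacted product, and some of the gap at 15.0 h may have been that product too. At 30.0 h the zeta and eta solids differ by 0.3 points, about the scatter, so I expected no change with base.

The forecast gave 97% for autumn, 97% for noon and no change, since “the limit looks like dissolution of the solid rather than the chemistry in solution”. The simulation gives 78.9% for autumn and 79.1% for noon, and for the trend no change: from the lowest base to the highest the part reacted moved by 0.18 points.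

    electrophile + nucleophile → acid set free + target (k = 1.90 M⁻¹ h⁻¹)
    nucleophile + acid set free ⇌ protonated nucleophile, settled at all times (K = 69000 M⁻¹)
    acid set free + free base ⇌ salt of the base, settled at all times (K = 18000 M⁻¹)
    solid electrophile ⇌ electrophile, rate k4*(cs4 - [electrophile]) while solid is left; crystals form when [electrophile] > cs4 (solubility = 9.10 mM, k = 0.0690 h⁻¹)
    electrophile + target → side product (k = 2.60 M⁻¹ h⁻¹)

In autumn at 2.00 d the electrophile stood at 19.0%, against my stock of 22.4%. A neighbouring flask, like autumn but with 34 mM of solid electrophile, I reckoned in mM with the same waiting time and inflow. The solid loses 19.6 mM, leaving 42.4%, and c(electrophile) is 4.49 mM, or 13.2% of that charge, so 44.4% has reacted. That flask holds 42.4% solid and 11.2% electrophile, with 46.4% reacted.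

All runs were computed for substances that don't exist.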